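Substrate, target and isomer of the product add up to the substrate charged, so any shortfall of the target reading against the substrate consumed is isomer.

- south-east: substrate 0.10 M; gas phase 45 mM (held); free catalyst 4.5 mol%; the very flask that is asked about, followed so far
- flask: substrate 0.10 M; gas phase 45 mM (held); free catalyst 4.5 mol%; time 10 d

south-east run (percent of the substrate charged)

| time / d | target / % |
|---|---|
| 0.417 | 25 |
| 1.25 | 46 |
| 2.50 | 57 |
| 4.00 | 61 |
| 5.00 | 64 |

(each reading ± 1.5 percentage points)

- at the start none of the gas is dissolved
- what was read earlier has a scatter of 1.5 percentage points, one standard deviation
- what may be going on: target <-> isomer of the product; gas phase <-> dissolved gas; substrate + dissolved gas + free catalyst -> free catalyst + target; 2 free catalyst -> spent catalyst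

- green: doubling the amount of free catalyst, all else as stated
- amber: doubling the transfer coefficient of the gas phase, all else as stated
- red: doubling the saturation concentration of gas phase, all else as stated

1. how much target there is at 10 d, in percent of the substrate charged
2. the change that raises the amount of target at 10 d, in percent of the substrate charged most ("none" if none brings more than 2 percentage points) (green / amber / red / none)
3. amount of target at 10 d, in percent of the substrate charged, after red

I assume that dissolved gas stands steady and that free catalyst dies in pairs, falling as 1/(1 + at). Substrate then decays pseudo-first-order in that falling catalyst, and the fraction consumed is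

X = 1 − (1 + at)^(−K).

I try a = 1.60 /d. The early readings need a ratio of logarithms of 2.14, and this a gives 2.15, so it stands, with K = 0.561. At 10 d this gives

X = 79.6 %.

At 5.00 d the gap between X and the reading is 6.8 percentage points. I replace the target curve by its mean, 46.9 % up to 4.00 d and 50.0 % up to 5.00 d. The leak is then

λ = gap/(mean target × time) = 0.0273 /d.

Holding target at its last reading afterwards leaves 64.0 % at 10 d; that reading went into the reckoning, so this shows consistency and no more. The weak link is the single gap, whose scatter moves the answer by 3.4 points. I pool it with the gap at 4.00 d, 6.5 points, and obtain the leak of target to isomer per day, λ = 0.0304 /d. This gives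

isomer = 17.3 %, target = 62.3 %.

Keeping the same share of isomer, I estimate that doubling K (red) gives 75.0 %, above the 67.2 % from doubling a (green).

The forecast stands at 71 %, red and 87 %: “Slow isomerisation can't be excluded”.

The flask gives 61.9 %, and red is best, reaching 70.4 %. At 10.0 d this flask holds 21.0 % of isomer of the product.

    target ⇌ isomer of the product (K = 12.1, k = 0.00154 /h)
    gas phase ⇌ dissolved gas, rate k2*(csat - [dissolved gas]) (kL = 2.71 /h)
    substrate + dissolved gas + free catalyst → free catalyst + target (k = 180 /M²/h)
    2 free catalyst → spent catalyst (k = 5.93 /M/h)

In the neighbour charged with 2.7 mol% of free catalyst, target ends at 58.3 %. Taking that as its mean, λ gives 17.7 % of isomer, and at the end that neighbour holds 18.5 %.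

The earlier runs and the new flask were generated by integration for substances that don't exist; scatter was added.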